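Late in Sunday's run, from 5.00 min to 6.00 min, target climbs 3.08 times as steeply as over the first 1.50 min. Drawn back, that late line meets zero at 1.54 min, the knee of the curve. Monday's colder run has its knee later, at 5.07 min, so Monday's flask makes little target in its first minutes.

| flask | substrate | rival reagent | solid reagent | temperature | remark | time |
|---|---|---|---|---|---|---|
| Monday's | 0.18 M | 0.072 M | 0.324 M | −10 °C | run made earlier |  |
| Sunday's | 0.18 M | 0.11 M | 0.324 M | 25 °C | run made earlier |  |
| south | 0.18 M | 0.144 M | 0.324 M | 25 °C |  | 8.0 min |
| north | 0.18 M | 0.144 M | 0.324 M |  | at −5 °C until 4.0 min, from then on at 55 °C | 8.0 min |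
| north-east | 0.18 M | 0.144 M | 0.324 M | 55 °C |  | 8.0 min |
| east | 0.18 M | 0.144 M | 0.324 M | −5 °C |  | 8.0 min |

| run | time / min | target / % | side product / % |
|---|---|---|---|
| Monday's | 8.00 | 3.2 | 0 |
| Monday's | 15.0 | 9.0 | 0.2 |
| Monday's | 30.0 | 22.6 | 0.5 |
| Sunday's | 1.50 | 2.0 | 0.4 |
| Sunday's | 3.00 | 6.5 | 2.0 |
| Sunday's | 5.00 | 14.2 | 2.6 |
| Sunday's | 6.00 | 18.3 | 3.8 |

(standard deviation of a reading: 0.3 percentage points)

- given per volume of solution although it is solid: solid reagent
- at the start none of the solid reagent is in solution

- the best flask by share of target in all that became target or side product; "all alike" if 1.5 percentage points covers them all (south / north / north-east / east / all alike)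
- share of target in all that became target or side product, south
- share of target in all that became target or side product, north
- share of target in all that became target or side product, north-east
- share of target in all that became target or side product, east

Past the knee I read the odds, side product over target, and divide them by c(rival reagent). This gives S, a selectivity factor: 1.89 /M on Sunday's last reading and 0.307 /M on Monday's, whose side product reading of 0.5% carries a scatter of 0.3 percentage points, so the slope is soft. The two lie 0.788 powers of ten apart. In reciprocal temperature, the step from 25 °C to 55 °C is 0.687 of the step between the runs, so I get 6.57 /M for S at 55 °C, the hot selectivity factor. In my reckoning the share, at a given c(rival reagent), stands at a level, the reciprocal of one plus S times c(rival reagent). My levels are 51.4% for north-east, 78.6% for south and 94.4% for east. North, cold until 4.0 min, gets the north-east level from me.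

The forecast names east as best and gives 79.3% for south, 56% for north, 57% for north-east and 94.5% for east, with the remark “North forms almost everything in its hot phase”; its north-east figure stands above my level.

The flasks give east as best, with 81.8% for south, 62.7% for north, 51.7% for north-east and 94.1% for east.

    solid reagent ⇌ partner, rate k1*(cs1 - [partner]) while solid is left; crystals form when [partner] > cs1 (solubility = 0.0990 M, k = 0.111 /min)
    substrate + partner → target (k = 2.25 /M/min, Ea = 52.0 kJ/mol)
    substrate + rival reagent → side product (k = 0.0610 /M/min, Ea = 68.0 kJ/mol)
    (constants at 25 °C)

North runs cold like east until 4.0 min, while north-east is hot from the start. At 4.00 min north holds 0.0331 M of partner, while north-east holds 0.00635 M, so north enters its hot half with a stock. The low solubility of partner is the main reason north-east stands at 51.7%, against 96.5% without it. Watch that stock. North's odds are 0.595, which is 0.629 of S times c(rival reagent).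

A neighbour of north with 0.36 M of rival reagent, that fraction of S held, has odds of 1.49 and so a share of 40.2%. The simulated flask gives 44.0%.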